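The pitfall I saw in the amber flask was to carry forward the latest pseudo-first-order constant of the violet run, which had the same charge.

| setting | violet | blue | grey | green | amber |
|---|---|---|---|---|---|
| starting material | 0.250 M | 0.130 M | 0.500 M | 0.250 M | 0.250 M |
| free catalyst | 0.0130 M | 0.0130 M | 0.0130 M | 0.0260 M | 0.0130 M |
| time |  |  |  |  | 200 min |

- violet run (time / min: [target] / M): 4.0: 0.0189; 8.9: 0.0448; 20: 0.0793; 45: 0.1220; 100: 0.1545
- blue run (time / min: [target] / M): 4.0: 0.0090; 8.9: 0.0167; 20: 0.0299; 45: 0.0444; 100: 0.0550
- grey run (time / min: [target] / M): 4.0: 0.0395; 8.9: 0.0872; 20: 0.1780; 45: 0.2939; 100: 0.3783
- green run (time / min: [target] / M): 4.0: 0.0510; 8.9: 0.0860; 20: 0.1279; 45: 0.1579; 100: 0.1753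

(each reading ± 0.002 M)

- Overall: starting material -> target, with free catalyst as catalyst.
- Constant volume, constant temperature.
- Bound and free are read together.
- An order is taken over about fifteen percent of the charge, up and down.

- reaction order in [free catalyst] at the outset, round the charge of the violet run, defined at two percent of the starting material turned into target
- reaction order in [starting material] at the outset, round the charge of the violet run, defined at two percent of the starting material turned into target (one fixed amount of target, the same in the runs compared)
- the blue run starts with 0.120 M less of starting material than the violet run, and with no target. Compared where both hold the same amount of starting material, once fifteen percent of what the blue run was charged with has turned into target, is the blue run faster, slower or alike (within a tenth)?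
- target in the amber run at 200 min, as a share of the starting material charged

I spent my reckoning on the amber share. I wrote L for the natural logarithm of the charge over the part of it still unconverted. The zero of my scale was a flask whose L grows in proportion to time. In the violet run L read 0.382, 0.669 and 0.962 at 20 min, 45 min and 100 min.

My bound from below was the violet share at 100 min, 61.8%, as the target readings rose throughout. My bound from above held the last constant, 0.00533 min⁻¹, for the further 100 min, which gave 77.6%. But that constant was already lower than the 0.0115 min⁻¹ of the stretch before, so the violet run had left the zero of the scale.

To tighten the floor, I let the constant go on falling at 0.0193 min⁻¹, and the share came to 66.8%. To tighten the ceiling, I looked at L against doublings of the time. It rose at 0.246 per doubling from 20 min to 45 min, and at 0.254 from 45 min to 100 min. This amount is the gain per doubling, the increase in L each time the elapsed time doubles. On the zero of the scale, a doubling would add as much as L already held. Adding the gain once to the violet L at 100 min gave 70.4% at 200 min. Both tightened edges were extrapolations, not strict bounds, and I committed to the middle of that bracket, 68.6%.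

The forecast gave order 1.5 in free catalyst, 1.05 in starting material, the blue run faster, and 67% for amber, at the lower edge of my bracket, on the ground that “This looks like catalyst dying, with substrate protecting it”.

The flask gave order 1.7 in free catalyst, 1.2 in starting material, the blue run faster, and 68.8% for amber, inside my bracket.

    free catalyst + starting material ⇌ catalyst-substrate complex, settled at all times (1.650 M⁻¹)
    catalyst-substrate complex + starting material ⇌ doubly bound catalyst, settled at all times (8.100 M⁻¹)
    doubly bound catalyst → target + catalyst-substrate complex (2.262 min⁻¹)
    free catalyst + impurity → spent catalyst
    2 free catalyst → 2 spent catalyst (5.628 M⁻¹ min⁻¹)

The reaction of two free catalyst to spent catalyst is the main reason that the amber flask stood at 68.8%: the run without that reaction reached 90.1%. From the violet reading at 100 min to 200 min in the amber flask, L gained 0.203, less than the 0.254 I carried. In the grey run the gain per doubling read 0.381 between 20 min and 45 min, which puts target at half of the grey charge at 31.7 min, and the grey run reaches that mark at 32.6 min.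

(Readings and results stem from a simulated flask for an exercise; the scatter is artificial.)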